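**Plan**

1. Numbering: tetrahydrofuran O1, C2 (aryl), C3 (CH2OH), C4 (aroyl), C5; C7 is the ketone carbon. The enabling feature is that the target is a 3-acyltetrahydrofuran in which C2 is at the aldehyde level and C7 can start as a tertiary allylic carbinol bonded to C5, so that C2=O1(+)–C5–C7–C4=C3 is a 2-oxonia-1,5-diene.
2. Retrosynthesis: cut C2–C3 and C4–C5 (reconnecting C5–C7) to a 2,4-diaryl-4-alkenyl-1,3-dioxolane; cut its two acetal C–O bonds to an aryl aldehyde and a 2-arylpent-3-ene-1,2-diol; cut C7–C4 of the diol to an α-silyloxy aryl ketone and an E-alkenylzinc reagent.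
3. Forward: the chain is joined at C7–C4 (step 5), the dioxolane is closed (step 8), and the only ring of the target arises in step 9 together with C2–C3 and C4–C5; phenol adjustment follows.
4. Stereochemistry: C7 (R) comes from a ligand-controlled alkenylzinc addition; a chair 2-oxonia-Cope transition state relays it to C2 (S) and C3 (R); C4 (S) comes from the aldol closure and is secured by base equilibration to the all-trans ketone.
5. A 4-mesyloxy group on the carbinol ring, exchanged for methoxy at the end, holds back ionisation at C7.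

Key step: step 9

Remark: the target is read from its SMILES as the (2S,3R,4S) all-trans isomer; the ligand enantiomer in step 5 is assumed to be the one that delivers the alkenyl group to the Si face of ketone 6, to be confirmed on the first batch.

**Route**

Step 1
Reactants: 1 3,4-dihydroxyacetophenone
Product: 2 4-acetyl-2-hydroxyphenyl methanesulfonate
Conditions: MsCl (1.0 equiv), K2CO3 (1.0 equiv), acetone, 0 °C
Reagents that add atoms: methanesulfonyl chloride, CS(Cl)(=O)=O
Why: The 4-hydroxyl is para to the acetyl group and therefore the more acidic phenol, so one equivalent of weak base should form its phenoxide selectively and MsCl should sulfonylate it (regioselective O-sulfonylation, the same site preference as the familiar 4-O-alkylation of 3,4-dihydroxyaryl ketones), with no stereocenter formed.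

Step 2
Reactants: 2 4-acetyl-2-hydroxyphenyl methanesulfonate
Product: 3 4-acetyl-2-(benzyloxy)phenyl methanesulfonate
Conditions: BnBr, K2CO3, DMF, rt
Reagents that add atoms: benzyl bromide, BrCc1ccccc1
Why: Williamson etherification of the one remaining phenol, under which the aryl mesylate and the methyl ketone are stable.

Step 3
Reactants: 3 4-acetyl-2-(benzyloxy)phenyl methanesulfonate
Product: 4 2-(benzyloxy)-4-[1-(tert-butyldimethylsilyloxy)ethenyl]phenyl methanesulfonate
Conditions: TBSOTf, Et3N, CH2Cl2, 0 °C
Reagents that add atoms: tert-butyldimethylsilyl trifluoromethanesulfonate, CC(C)(C)[Si](C)(C)OS(=O)(=O)C(F)(F)F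
Why: Soft enolisation of the aryl methyl ketone with a silyl triflate and an amine gives the silyl enol ether (silyl enol ether formation), for which only one regiochemistry exists and which needs no strong base that could attack the mesylate.

Step 4
Reactants: 4 2-(benzyloxy)-4-[1-(tert-butyldimethylsilyloxy)ethenyl]phenyl methanesulfonate
Product: 6 2-(benzyloxy)-4-[(tert-butyldimethylsilyloxy)acetyl]phenyl methanesulfonate, via silyloxy oxirane 5 (not isolated)
Conditions: mCPBA, CH2Cl2, 0 °C → rt
Reagents that add atoms: mCPBA (3-chloroperoxybenzoic acid), OOC(=O)c1cccc(Cl)c1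
Why: Rubottom oxidation, in which the electron-rich enol ether is epoxidised and the silyloxy oxirane opens with a 1,4-shift of silicon to the new oxygen, so that the α-oxygen arrives already protected and the transient oxirane center is lost again.

Step 5
Reactants: 6 2-(benzyloxy)-4-[(tert-butyldimethylsilyloxy)acetyl]phenyl methanesulfonate; 7 benzyl propargyl ether
Product: 10 2-(benzyloxy)-4-[(2R,3E)-5-(benzyloxy)-1-(tert-butyldimethylsilyloxy)-2-hydroxypent-3-en-2-yl]phenyl methanesulfonate, via alkenylzirconocene chloride 8 (not isolated), via alkenyl(methyl)zinc 9 (not isolated)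
Conditions: Cp2Zr(H)Cl, CH2Cl2, rt; Me2Zn, toluene, −78 °C; then 6, Ti(OiPr)4 (1.2 equiv), trans-1,2-bis[(2-hydroxy-7,7-dimethylbicyclo[2.2.1]heptan-1-yl)methanesulfonamido]cyclohexane (10 mol %), toluene, rt; aq. NH4Cl
Reagents that add atoms: none
Why: Syn hydrozirconation of the terminal alkyne places the metal at the terminus (E-alkenyl), exchange to zinc follows, and the ligand-controlled, titanium-mediated 1,2-addition of the alkenylzinc to the aryl ketone (catalytic asymmetric alkenylation of ketones) should set C7 as R by delivery to the Si face, the ligand distinguishing the flat aryl group from the CH2OSi arm.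

Step 6
Reactants: 10 2-(benzyloxy)-4-[(2R,3E)-5-(benzyloxy)-1-(tert-butyldimethylsilyloxy)-2-hydroxypent-3-en-2-yl]phenyl methanesulfonate
Product: 11 2-(benzyloxy)-4-[(2R,3E)-5-(benzyloxy)-1,2-dihydroxypent-3-en-2-yl]phenyl methanesulfonate
Conditions: Bu4NF, AcOH, THF, 0 °C
Reagents that add atoms: none
Why: Fluoride-mediated desilylation of the primary silyl ether, buffered with acetic acid so that neither the aryl mesylate nor the tertiary allylic carbinol is disturbed and C7 stays R.

Step 7
Reactants: 12 3-(benzyloxy)-4-methoxybenzaldehyde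
Product: 13 3-(benzyloxy)-4-methoxybenzaldehyde dimethyl acetal
Conditions: HC(OMe)3, p-TsOH·H2O (cat.), MeOH, rt; NaHCO3
Reagents that add atoms: trimethyl orthoformate, COC(OC)OC; methanol, CO
Why: Acid-catalysed acetalisation driven by the orthoformate as water scavenger gives the dimethyl acetal, which is the mild acetal donor needed for the acid-sensitive diol.

Step 8
Reactants: 11 2-(benzyloxy)-4-[(2R,3E)-5-(benzyloxy)-1,2-dihydroxypent-3-en-2-yl]phenyl methanesulfonate; 13 3-(benzyloxy)-4-methoxybenzaldehyde dimethyl acetal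
Product: 14 (4R)-2-[3-(benzyloxy)-4-methoxyphenyl]-4-[3-(benzyloxy)-4-(methanesulfonyloxy)phenyl]-4-[(E)-3-(benzyloxy)prop-1-enyl]-1,3-dioxolane (both epimers at the acetal carbon)
Conditions: PPTS (cat.), 5 Å molecular sieves, CH2Cl2, rt
Reagents that add atoms: none
Why: Transacetalisation under the weak acid PPTS with removal of methanol closes the dioxolane without breaking the C7–O bond (R retained), and both acetal epimers are acceptable because the acetal carbon becomes trigonal in step 9.

Step 9
Reactants: 14 (4R)-2-[3-(benzyloxy)-4-methoxyphenyl]-4-[3-(benzyloxy)-4-(methanesulfonyloxy)phenyl]-4-[(E)-3-(benzyloxy)prop-1-enyl]-1,3-dioxolane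
Product: 17 (2S,3R,4S)-2-[3-(benzyloxy)-4-methoxyphenyl]-3-[(benzyloxy)methyl]-4-[3-(benzyloxy)-4-(methanesulfonyloxy)benzoyl]tetrahydrofuran, via ring-opened oxocarbenium tin alkoxide 15 (not isolated), via tin enolate methyleneoxonium ion 16 (not isolated)
Conditions: SnCl4 (2 equiv), CH2Cl2, −78 → −20 °C; aq. NaHCO3
Reagents that add atoms: none
Why: SnCl4 should open the dioxolane reversibly at the bond from the acetal carbon to the tertiary oxygen, giving the E-oxocarbenium ion 15 on O1 with a tin alkoxide on C7, and a chair 2-oxonia-Cope shift (the concerted counterpart of Prins attack followed by pinacol shift) then forms C2–C3, breaks C5–C7 and gives the tin enolate 16, whose C4 adds to the methyleneoxonium carbon C5. The closest known reaction type is the SnCl4-promoted Prins–pinacol rearrangement of 4-alkenyl-1,3-dioxolanes to 3-acyltetrahydrofurans. The tetrahydrofuran, the only ring formed, closes through the C4–C5 aldol bond in a 5-(enolexo)-endo-trig mode. C2 and C3 are set together in the chair, where the E-oxocarbenium ion and the E-alkene place the C2 aryl group and the C3 benzyloxymethyl group equatorial (2,3-trans), and the R carbinol with its aryl group equatorial, the arrangement that leads to the Z-enolate and avoids allylic 1,3-strain between that ring and the C3 branch, selects the chair leading to 2S,3R. C4 is set in the aldol closure, in which the Z-enolate should react through the conformer with C3–H in the enolate plane to give the 3,4-trans (4S) ketone, which is also the more stable epimer and is equilibrated in step 10. The step needs the shift to outrun heterolysis of the tertiary benzylic allylic C7–O bond and needs one chair to dominate; the 4-mesyloxy group on the carbinol ring destabilises the C7 cation, the low temperature and the ordered chair do the rest, and only the ion on O1 has the six-atom array needed for the shift.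

Step 10
Reactants: 17 (2S,3R,4S)-2-[3-(benzyloxy)-4-methoxyphenyl]-3-[(benzyloxy)methyl]-4-[3-(benzyloxy)-4-(methanesulfonyloxy)benzoyl]tetrahydrofuran
Product: 18 (2S,3R,4S)-2-[3-(benzyloxy)-4-methoxyphenyl]-3-[(benzyloxy)methyl]-4-[3-(benzyloxy)-4-hydroxybenzoyl]tetrahydrofuran
Conditions: NaOH (2 M aq.), MeOH–THF, rt; then 1 M HCl
Reagents that add atoms: none
Why: Hydroxide cleaves the aryl mesylate at sulfur (sulfonate ester cleavage with S–O scission, eased by the para ketone that makes the phenoxide a good leaving group), and the same medium equilibrates any 3,4-cis ketone through its enolate to the all-trans epimer while C2 and C3 are not enolisable.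

Step 11
Reactants: 18 (2S,3R,4S)-2-[3-(benzyloxy)-4-methoxyphenyl]-3-[(benzyloxy)methyl]-4-[3-(benzyloxy)-4-hydroxybenzoyl]tetrahydrofuran
Product: 19 (2S,3R,4S)-2-[3-(benzyloxy)-4-methoxyphenyl]-3-[(benzyloxy)methyl]-4-[3-(benzyloxy)-4-methoxybenzoyl]tetrahydrofuran
Conditions: MeI, K2CO3, acetone, rt
Reagents that add atoms: iodomethane, CI
Why: Williamson methylation of the phenoxide, which K2CO3 forms selectively because the ketone α-hydrogen is far less acidic, so no stereocenter is touched.

Step 12
Reactants: 19 (2S,3R,4S)-2-[3-(benzyloxy)-4-methoxyphenyl]-3-[(benzyloxy)methyl]-4-[3-(benzyloxy)-4-methoxybenzoyl]tetrahydrofuran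
Product: 20 (2S,3R,4S)-2-(3-hydroxy-4-methoxyphenyl)-3-(hydroxymethyl)-4-(3-hydroxy-4-methoxybenzoyl)tetrahydrofuran (CNP0234761.1)
Conditions: H2 (1 atm), Pd/C, EtOAc–MeOH, rt
Reagents that add atoms: none
Why: Heterogeneous hydrogenolysis removes the two aryl benzyl ethers and the primary alkyl benzyl ether under neutral conditions, under which the electron-rich aryl ketone and the cyclic benzylic C2–O1 bond should react more slowly, and the three stereocenters are not involved.

**Compound list**

1 | 3,4-dihydroxyacetophenone | CC(=O)c1ccc(O)c(O)c1 | starting material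
2 | 4-acetyl-2-hydroxyphenyl methanesulfonate | CC(=O)c1ccc(OS(C)(=O)=O)c(O)c1 | intermediate
3 | 4-acetyl-2-(benzyloxy)phenyl methanesulfonate | CC(=O)c1ccc(OS(C)(=O)=O)c(OCc2ccccc2)c1 | intermediate
4 | 2-(benzyloxy)-4-[1-(tert-butyldimethylsilyloxy)ethenyl]phenyl methanesulfonate | C=C(O[Si](C)(C)C(C)(C)C)c1ccc(OS(C)(=O)=O)c(OCc2ccccc2)c1 | intermediate
5 | 2-(benzyloxy)-4-[2-(tert-butyldimethylsilyloxy)oxiran-2-yl]phenyl methanesulfonate (racemic, not isolated) | CC(C)(C)[Si](C)(C)OC1(CO1)c1ccc(OS(C)(=O)=O)c(OCc2ccccc2)c1 | intermediate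
6 | 2-(benzyloxy)-4-[(tert-butyldimethylsilyloxy)acetyl]phenyl methanesulfonate | CC(C)(C)[Si](C)(C)OCC(=O)c1ccc(OS(C)(=O)=O)c(OCc2ccccc2)c1 | intermediate
7 | benzyl propargyl ether | C#CCOCc1ccccc1 | starting material
8 | [(E)-3-(benzyloxy)prop-1-enyl]zirconocene chloride (not isolated) | Cl[Zr+2]/C=C/COCc1ccccc1.[cH-]1cccc1.[cH-]1cccc1 | intermediate
9 | [(E)-3-(benzyloxy)prop-1-enyl](methyl)zinc (not isolated) | C[Zn]/C=C/COCc1ccccc1 | intermediate
10 | 2-(benzyloxy)-4-[(2R,3E)-5-(benzyloxy)-1-(tert-butyldimethylsilyloxy)-2-hydroxypent-3-en-2-yl]phenyl methanesulfonate | C(OCc1ccccc1)/C=C/[C@@](O)(c1ccc(OS(C)(=O)=O)c(OCc2ccccc2)c1)CO[Si](C)(C)C(C)(C)C | intermediate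
11 | 2-(benzyloxy)-4-[(2R,3E)-5-(benzyloxy)-1,2-dihydroxypent-3-en-2-yl]phenyl methanesulfonate | C(OCc1ccccc1)/C=C/[C@@](O)(c1ccc(OS(C)(=O)=O)c(OCc2ccccc2)c1)CO | intermediate
12 | 3-(benzyloxy)-4-methoxybenzaldehyde | COc1ccc(C=O)cc1OCc1ccccc1 | starting material
13 | 3-(benzyloxy)-4-methoxybenzaldehyde dimethyl acetal | COc1ccc(C(OC)OC)cc1OCc1ccccc1 | intermediate
14 | (4R)-2-[3-(benzyloxy)-4-methoxyphenyl]-4-[3-(benzyloxy)-4-(methanesulfonyloxy)phenyl]-4-[(E)-3-(benzyloxy)prop-1-enyl]-1,3-dioxolane, both acetal epimers | C(OCc1ccccc1)/C=C/[C@@]1(c2ccc(OS(C)(=O)=O)c(OCc3ccccc3)c2)COC(c2ccc(OC)c(OCc3ccccc3)c2)O1 | intermediate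
15 | E-oxocarbenium ion on O1 with SnCl4-bound alkoxide on (R)-C7 (not isolated) | COc1ccc(/C=[O+]/C[C@](O[Sn-](Cl)(Cl)(Cl)Cl)(c2ccc(OS(C)(=O)=O)c(OCc3ccccc3)c2)/C=C/COCc2ccccc2)cc1OCc1ccccc1 | intermediate
16 | (2S,3R) Z-tin enolate carrying the O1 methyleneoxonium ion (not isolated) | C=[O+][C@H](c1ccc(OC)c(OCc2ccccc2)c1)[C@@H](COCc1ccccc1)/C=C(\O[Sn-](Cl)(Cl)(Cl)Cl)c1ccc(OS(C)(=O)=O)c(OCc2ccccc2)c1 | intermediate
17 | (2S,3R,4S)-2-[3-(benzyloxy)-4-methoxyphenyl]-3-[(benzyloxy)methyl]-4-[3-(benzyloxy)-4-(methanesulfonyloxy)benzoyl]tetrahydrofuran (all-trans) | CS(=O)(=O)Oc1ccc(C(=O)[C@@H]2CO[C@H](c3ccc(OC)c(OCc4ccccc4)c3)[C@H]2COCc2ccccc2)cc1OCc1ccccc1 | intermediate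
18 | (2S,3R,4S)-2-[3-(benzyloxy)-4-methoxyphenyl]-3-[(benzyloxy)methyl]-4-[3-(benzyloxy)-4-hydroxybenzoyl]tetrahydrofuran | Oc1ccc(C(=O)[C@@H]2CO[C@H](c3ccc(OC)c(OCc4ccccc4)c3)[C@H]2COCc2ccccc2)cc1OCc1ccccc1 | intermediate
19 | (2S,3R,4S)-2-[3-(benzyloxy)-4-methoxyphenyl]-3-[(benzyloxy)methyl]-4-[3-(benzyloxy)-4-methoxybenzoyl]tetrahydrofuran | COc1ccc(C(=O)[C@@H]2CO[C@H](c3ccc(OC)c(OCc4ccccc4)c3)[C@H]2COCc2ccccc2)cc1OCc1ccccc1 | intermediate
20 | (2S,3R,4S)-2-(3-hydroxy-4-methoxyphenyl)-3-(hydroxymethyl)-4-(3-hydroxy-4-methoxybenzoyl)tetrahydrofuran (CNP0234761.1) | COc1ccc(C(=O)[C@@H]2CO[C@H](c3ccc(OC)c(O)c3)[C@H]2CO)cc1O | target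

**Count**

Total steps: 12. Longest linear sequence: 11 steps (1 to 20 through steps 1–6 and 8–12; step 7 is a one-step side branch).

**Steps most likely to fail**

Step 9. The process at risk is heterolysis of the tertiary, benzylic and allylic C7–O bond under SnCl4 before the sigmatropic shift. That would consume the acetal and, if reversible, wear down the transfer of configuration from C7. The fallback sets out from diol 11 and comes back at ketone 17. It keeps the same two bond formations but generates the oxocarbenium ion regiospecifically, with a silyl ether instead of a metal alkoxide on C7.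
- The primary hydroxyl of 11 is acylated with 3-benzyloxy-4-methoxybenzoyl chloride (pyridine, DMAP, CH2Cl2, 0 °C) to give the primary 3-benzyloxy-4-methoxybenzoate F1.
- The tertiary hydroxyl is silylated with N-(trimethylsilyl)imidazole to give the trimethylsilyl ether F2.
- Reduction of the ester with iBu2AlH at −78 °C and trapping of the aluminium hemiacetal with Ac2O, pyridine and DMAP (reductive acetylation) gives the α-acetoxy ether F3.
- With a substoichiometric amount of TMSOTf in CH2Cl2 at −78 °C, F3 should lose acetate to the same E-oxocarbenium ion on O1. The 2-oxonia-Cope shift then gives a silyl enol ether, which closes on the methyleneoxonium ion in a Mukaiyama-type aldol to give 17 with loss of trimethylsilyl acetate.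

Step 5. The process at risk is an unselective background addition, which would give low enantiomeric purity at C7. The α-silyloxy ketone is more electrophilic than a plain aryl alkyl ketone, and its α-oxygen can bind zinc or titanium. The fallback sets out from ketone 6 and comes back at diol 11 by classical resolution.
- Addition of reagent 9 to 6 with Ti(OiPr)4 and the racemic ligand gives the racemic tertiary alcohol F4.
- Bu4NF and AcOH give the racemic diol F5.
- Steglich esterification of the primary hydroxyl with (S)-2-methoxy-2-phenylacetic acid (DCC, DMAP) gives the mixture of two diastereomeric esters F6.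
- Chromatography or crystallisation separates the ester of the (R)-carbinol F7, whose configuration is to be assigned by X-ray analysis or by correlation.
- K2CO3 in MeOH at 0 °C releases 11.

Step 1. The process at risk is over-sulfonylation and loss of site selectivity, because the remaining phenol of the monomesylate is about as acidic as the 4-hydroxyl of 1. The fallback sets out from 1 and comes back at 3, bypassing 2. It marks the 4-oxygen by alkylation, where the mono-ether is less acidic than 1 and the site preference is well established.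
- Allyl bromide and K2CO3 (1 equiv) in acetone give 4-allyloxy-3-hydroxyacetophenone F8.
- BnBr and K2CO3 give 4-allyloxy-3-benzyloxyacetophenone F9.
- Pd(PPh3)4 and morpholine in THF remove the allyl group (Tsuji–Trost deallylation) to give 3-benzyloxy-4-hydroxyacetophenone F10.
- MsCl and Et3N then give 3.

**Further compounds**

F1 | step 9 | (2R,3E)-2-[3-(benzyloxy)-4-(methanesulfonyloxy)phenyl]-5-(benzyloxy)-2-hydroxypent-3-enyl 3-(benzyloxy)-4-methoxybenzoate | C(OCc1ccccc1)/C=C/[C@@](O)(c1ccc(OS(C)(=O)=O)c(OCc2ccccc2)c1)COC(=O)c1ccc(OC)c(OCc2ccccc2)c1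
F2 | step 9 | trimethylsilyl ether of F1 at the tertiary hydroxyl (2R,3E) | C(OCc1ccccc1)/C=C/[C@@](O[Si](C)(C)C)(c1ccc(OS(C)(=O)=O)c(OCc2ccccc2)c1)COC(=O)c1ccc(OC)c(OCc2ccccc2)c1
F3 | step 9 | α-acetoxy ether from F2: acetoxy[3-(benzyloxy)-4-methoxyphenyl]methyl ether of the primary oxygen, (2R,3E), both epimers at the acetal carbon | C(OCc1ccccc1)/C=C/[C@@](O[Si](C)(C)C)(c1ccc(OS(C)(=O)=O)c(OCc2ccccc2)c1)COC(OC(C)=O)c1ccc(OC)c(OCc2ccccc2)c1
F4 | step 5 | racemic 10 | C(OCc1ccccc1)/C=C/C(O)(c1ccc(OS(C)(=O)=O)c(OCc2ccccc2)c1)CO[Si](C)(C)C(C)(C)C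
F5 | step 5 | racemic 11 | C(OCc1ccccc1)/C=C/C(O)(c1ccc(OS(C)(=O)=O)c(OCc2ccccc2)c1)CO
F6 | step 5 | primary (S)-2-methoxy-2-phenylacetate of F5, mixture of the two carbinol diastereomers | C(OCc1ccccc1)/C=C/C(O)(c1ccc(OS(C)(=O)=O)c(OCc2ccccc2)c1)COC(=O)[C@@H](OC)c1ccccc1
F7 | step 5 | primary (S)-2-methoxy-2-phenylacetate of the (R)-diol 11 | C(OCc1ccccc1)/C=C/[C@@](O)(c1ccc(OS(C)(=O)=O)c(OCc2ccccc2)c1)COC(=O)[C@@H](OC)c1ccccc1
F8 | step 1 | 4-allyloxy-3-hydroxyacetophenone | CC(=O)c1ccc(OCC=C)c(O)c1
F9 | step 1 | 4-allyloxy-3-benzyloxyacetophenone | CC(=O)c1ccc(OCC=C)c(OCc2ccccc2)c1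
F10 | step 1 | 3-benzyloxy-4-hydroxyacetophenone | CC(=O)c1ccc(O)c(OCc2ccccc2)c1
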